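In drimane numbering, ring B of the target holds the diene C6=C7–C8(=C12) between the sp3 carbons C5 and C9. This is the imprint of a Diels–Alder reaction with a vinylallene, C5=C6–C7=C8=C12, as the diene. Cutting C5–C10 and C8–C9 opens rings A and B together and gives the acyclic tetraenal 14. In 14 the (E)-enal C9=C10 is tied to C5 by the chain C1–C4, which carries the gem-dimethyl group and a (3R)-silyloxy group. One aluminium-promoted cycloaddition closes both rings, sets C5, C9 and C10 from C3, and leaves the diene finished. Inversion at C3 and etherification of C11 with umbelliferone complete the route.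

Key step: step 9

Numbering: C1–C12 in the text are drimane locants (ring A = C1–C5 and C10; ring B = C5–C10; C11 = OCH2 carbon on C9; C12 = exocyclic CH2 on C8). They are also used for the matching atoms of open-chain compounds. Locants inside compound names are systematic.

Assumption: the (R)-SEGPHOS iridium catalyst is taken to add the prenyl unit to the aldehyde face that gives (6R)-5; if the sense were opposite, the (S)-ligand would be used and nothing else would change.

Step 1
Reactants: 1 methyl geranate
Product: 3 methyl (2E)-3-methyl-6-oxohex-2-enoate, via secondary ozonide 2 (not isolated)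
Conditions: O3, CH2Cl2, −78 °C (Sudan Red 7B as end-point dye); then Me2S, −78 °C → rt
Reagents that add atoms: ozone, [O-][O+]=O
Why: Chemoselective ozonolysis with reductive work-up, in which electrophilic ozone should consume the electron-rich trisubstituted distal alkene well before the ester-conjugated alkene, whose (E)-geometry (later C9=C10) is kept.

Step 2
Reactants: 3 methyl (2E)-3-methyl-6-oxohex-2-enoate, 4 3-methylbuta-1,2-diene
Product: 5 methyl (2E,6R)-6-hydroxy-3,7,7-trimethylnona-2,8-dienoate
Conditions: Ir(η3-C3H5)[(R)-SEGPHOS][κ2-C,O-C6H2(Cl)(NO2)CO2] (5 mol %, preformed from [Ir(cod)Cl]2, (R)-SEGPHOS, 4-chloro-3-nitrobenzoic acid, allyl acetate, Cs2CO3), i-PrOH, PhMe, 50 °C, sealed tube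
Reagents that add atoms: none
Why: Krische-type transfer-hydrogenative reverse prenylation, in which the iridium hydride made from i-PrOH hydrometallates the allene and the prenyliridium adds through its tertiary carbon in a closed chair transition state, the chiral ligand choosing the aldehyde face that sets C3 as (R), while the base-free preformed catalyst should leave the enoate alone.

Step 3
Reactants: 5 methyl (2E,6R)-6-hydroxy-3,7,7-trimethylnona-2,8-dienoate
Product: 6 methyl (2E,6R)-6-(tert-butyldimethylsilyloxy)-3,7,7-trimethylnona-2,8-dienoate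
Conditions: TBSOTf, 2,6-lutidine, CH2Cl2, 0 °C
Reagents that add atoms: tert-butyldimethylsilyl trifluoromethanesulfonate, CC(C)(C)[Si](C)(C)OS(=O)(=O)C(F)(F)F
Why: Silyl ether formation with a silyl triflate and a hindered pyridine base is strong enough for a neopentyl-type secondary alcohol and does not touch the stereocentre.

Step 4
Reactants: 6 methyl (2E,6R)-6-(tert-butyldimethylsilyloxy)-3,7,7-trimethylnona-2,8-dienoate
Product: 8 methyl (2E,6R)-6-(tert-butyldimethylsilyloxy)-3,7,7-trimethyl-8-oxooct-2-enoate, via vicinal diol 7 (not isolated)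
Conditions: OsO4 (2 mol %), NaIO4, 2,6-lutidine, dioxane/H2O (3:1), rt
Reagents that add atoms: osmium tetroxide, O=[Os](=O)(=O)=O; sodium periodate, [Na+].[O-]I(=O)(=O)=O
Why: Lemieux–Johnson cleavage, in which osmium tetroxide should attack the electron-neutral monosubstituted vinyl group faster than the electron-poor trisubstituted enoate alkene and periodate cleaves diol 7 as it forms, so that no metathesis catalyst, which could ring-close this diene to a cyclohexene, is needed.

Step 5
Reactants: 8 methyl (2E,6R)-6-(tert-butyldimethylsilyloxy)-3,7,7-trimethyl-8-oxooct-2-enoate, 9 iodoform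
Product: 10 methyl (2E,6R,8E)-6-(tert-butyldimethylsilyloxy)-9-iodo-3,7,7-trimethylnona-2,8-dienoate
Conditions: CrCl2, dioxane/THF (6:1), 0 °C → rt
Reagents that add atoms: none
Why: Takai olefination, in which the gem-dichromium species from iodoform adds to the non-enolisable aldehyde and eliminates to the (E)-iodoalkene (C5=C6), a geometry reinforced by the quaternary neighbour C4, while ester and silyl ether are inert to divalent chromium.

Step 6
Reactants: 10 methyl (2E,6R,8E)-6-(tert-butyldimethylsilyloxy)-9-iodo-3,7,7-trimethylnona-2,8-dienoate, 11 tributyl(propa-1,2-dien-1-yl)stannane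
Product: 12 methyl (2E,6R,8E)-6-(tert-butyldimethylsilyloxy)-3,7,7-trimethyldodeca-2,8,10,11-tetraenoate
Conditions: Pd2(dba)3 (2.5 mol %), AsPh3 (20 mol %), DMF, rt, dark
Reagents that add atoms: none
Why: Stille coupling, in which the alkenyl iodide adds oxidatively to zerovalent palladium with retention, the allenyl group passes from tin to palladium and reductive elimination should give the (E)-vinylallene at room temperature, mild enough to avoid a premature thermal cycloaddition.

Step 7
Reactants: 12 methyl (2E,6R,8E)-6-(tert-butyldimethylsilyloxy)-3,7,7-trimethyldodeca-2,8,10,11-tetraenoate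
Product: 13 (2E,6R,8E)-6-(tert-butyldimethylsilyloxy)-3,7,7-trimethyldodeca-2,8,10,11-tetraen-1-ol
Conditions: i-Bu2AlH (2.5 equiv), CH2Cl2, −78 °C; aq. potassium sodium tartrate
Reagents that add atoms: none
Why: 1,2-Reduction of a conjugated ester with an aluminium hydride gives the allylic alcohol at low temperature without hydroalumination of the allene and without change of either alkene geometry.

Step 8
Reactants: 13 (2E,6R,8E)-6-(tert-butyldimethylsilyloxy)-3,7,7-trimethyldodeca-2,8,10,11-tetraen-1-ol
Product: 14 (2E,6R,8E)-6-(tert-butyldimethylsilyloxy)-3,7,7-trimethyldodeca-2,8,10,11-tetraenal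
Conditions: MnO2 (activated, excess), CH2Cl2, rt; used at once
Reagents that add atoms: none
Why: Heterogeneous allylic oxidation with MnO2 is neutral, stops at the enal and keeps the (2E)-geometry that later fixes C9 relative to C10.

Step 9
Reactants: 14 (2E,6R,8E)-6-(tert-butyldimethylsilyloxy)-3,7,7-trimethyldodeca-2,8,10,11-tetraenal
Product: 15 (1R,4aS,6R,8aR)-6-(tert-butyldimethylsilyloxy)-5,5,8a-trimethyl-2-methylidene-1,2,4a,5,6,7,8,8a-octahydronaphthalene-1-carbaldehyde
Conditions: Me2AlCl (1.2 equiv), CH2Cl2 (0.01 M), −78 → −20 °C; cold pH 7 phosphate buffer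
Reagents that add atoms: none
Why: Me2AlCl binds the formyl oxygen, lowers the LUMO of the (E)-C9=C10 enal and scavenges stray acid, so that the enal adds suprafacially across C5=C6–C7=C8 in a concerted, asynchronous [4+2] in which the central allene carbon C8 is a diene terminus and the orthogonal C8=C12 bond stays behind as the exocyclic methylene. The closest known reaction types are the type 1 intramolecular Diels–Alder reaction of vinylallenes and the alkylaluminium-chloride-promoted cyclisation of 1,7,9-decatrienals to trans-decalins with an angular methyl group. Ring B (C5–C10) closes as the new cyclohexene through both new bonds, C5–C10 and C8–C9, whereas ring A (C1–C5, C10) closes through C5–C10 alone as the six-membered ring completed by the four-atom tether C1–C4 folded as a chair. C9 relative to C10 follows from the (E)-enal geometry (formyl cis to the C10 methyl), C5 relative to C10 from the endo placement of the aluminium-bound formyl group together with the (E)-C5=C6 geometry (H5 trans to the methyl, trans fusion), and the absolute sense of all three from C3, whose bulky silyloxy group stays equatorial on the chair tether. The step needs the vinylallene to react as the diene, endo over exo folding and one diene face: the linear allene makes the s-cis form easy to reach, the C4 gem-dimethyl group favours the folded chain, overlap with the complexed carbonyl favours endo, and the (3R)-centre next to C4 selects the face. The cold buffered quench should keep the β,γ-unsaturated aldehyde from sliding into conjugation.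

Step 10
Reactants: 15 (1R,4aS,6R,8aR)-6-(tert-butyldimethylsilyloxy)-5,5,8a-trimethyl-2-methylidene-1,2,4a,5,6,7,8,8a-octahydronaphthalene-1-carbaldehyde
Product: 16 [(1R,4aS,6R,8aR)-6-(tert-butyldimethylsilyloxy)-5,5,8a-trimethyl-2-methylidene-1,2,4a,5,6,7,8,8a-octahydronaphthalen-1-yl]methanol
Conditions: NaBH4, MeOH, 0 °C
Reagents that add atoms: none
Why: Borohydride 1,2-reduction is faster than enolisation, so the labile aldehyde is removed before C9 can epimerise or the alkene can migrate.

Step 11
Reactants: 16 [(1R,4aS,6R,8aR)-6-(tert-butyldimethylsilyloxy)-5,5,8a-trimethyl-2-methylidene-1,2,4a,5,6,7,8,8a-octahydronaphthalen-1-yl]methanol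
Product: 17 [(1R,4aS,6R,8aR)-6-(tert-butyldimethylsilyloxy)-5,5,8a-trimethyl-2-methylidene-1,2,4a,5,6,7,8,8a-octahydronaphthalen-1-yl]methyl acetate
Conditions: Ac2O, pyridine, DMAP (cat.), CH2Cl2, rt
Reagents that add atoms: acetic anhydride, CC(=O)OC(C)=O
Why: DMAP-catalysed acetylation masks the primary C11 alcohol so that only C3 is oxidised later.

Step 12
Reactants: 17 [(1R,4aS,6R,8aR)-6-(tert-butyldimethylsilyloxy)-5,5,8a-trimethyl-2-methylidene-1,2,4a,5,6,7,8,8a-octahydronaphthalen-1-yl]methyl acetate
Product: 18 [(1R,4aS,6R,8aR)-6-hydroxy-5,5,8a-trimethyl-2-methylidene-1,2,4a,5,6,7,8,8a-octahydronaphthalen-1-yl]methyl acetate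
Conditions: HF·pyridine, pyridine, THF, 0 °C → rt (plastic vessel)
Reagents that add atoms: none
Why: Fluoride-driven cleavage of the Si–O bond in a pyridine-buffered medium removes the hindered silyl ether without hydrolysing the acetate or protonating the diene.

Step 13
Reactants: 18 [(1R,4aS,6R,8aR)-6-hydroxy-5,5,8a-trimethyl-2-methylidene-1,2,4a,5,6,7,8,8a-octahydronaphthalen-1-yl]methyl acetate
Product: 19 [(1R,4aS,8aR)-5,5,8a-trimethyl-2-methylidene-6-oxo-1,2,4a,5,6,7,8,8a-octahydronaphthalen-1-yl]methyl acetate
Conditions: Dess–Martin periodinane, pyridine, CH2Cl2, 0 °C → rt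
Reagents that add atoms: none
Why: Dess–Martin oxidation turns the hindered equatorial alcohol into the C3 ketone under nearly neutral conditions, and no stereocentre is at risk because C4 is quaternary and C2 is a methylene group.

Step 14
Reactants: 19 [(1R,4aS,8aR)-5,5,8a-trimethyl-2-methylidene-6-oxo-1,2,4a,5,6,7,8,8a-octahydronaphthalen-1-yl]methyl acetate
Product: 21 [(1R,4aS,6S,8aR)-6-hydroxy-5,5,8a-trimethyl-2-methylidene-1,2,4a,5,6,7,8,8a-octahydronaphthalen-1-yl]methanol, via axial hydroxy acetate 20 (not isolated)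
Conditions: LiBH(s-Bu)3 (1.5 equiv), THF, −78 °C; then MeOH, aq. NaOH, rt; then H2O2, 0 °C
Reagents that add atoms: none
Why: Sterically controlled ketone reduction, in which the bulky trialkylborohydride avoids the axial path screened by the axial hydrogens on C1 and C5 and delivers hydride from the equatorial side to set the axial (3S)-alcohol, as is usual for 4,4-dimethyl-3-oxo terpenoids, after which hydroxide saponifies the acetate before the borane is oxidised.

Step 15
Reactants: 21 [(1R,4aS,6S,8aR)-6-hydroxy-5,5,8a-trimethyl-2-methylidene-1,2,4a,5,6,7,8,8a-octahydronaphthalen-1-yl]methanol, 22 umbelliferone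
Product: 23 7-{[(1R,4aS,6S,8aR)-6-hydroxy-5,5,8a-trimethyl-2-methylidene-1,2,4a,5,6,7,8,8a-octahydronaphthalen-1-yl]methoxy}-2H-chromen-2-one
Conditions: PPh3, DIAD, THF, 0 °C → rt
Reagents that add atoms: none
Why: Mitsunobu etherification, in which the acidic phenol displaces the alkoxyphosphonium ion formed at the primary C11 alcohol while the axial neopentyl-type C3 alcohol is too hindered to be activated, and no stereocentre changes because substitution occurs at a CH2 group.

Compound list
1 | methyl geranate, methyl (2E)-3,7-dimethylocta-2,6-dienoate | CC(C)=CCC/C(C)=C/C(=O)OC | starting material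
2 | methyl (2E)-5-(5,5-dimethyl-1,2,4-trioxolan-3-yl)-3-methylpent-2-enoate (secondary ozonide, both ring epimers) | CC1(C)OOC(CC/C(C)=C/C(=O)OC)O1 | intermediate
3 | methyl (2E)-3-methyl-6-oxohex-2-enoate | O=CCC/C(C)=C/C(=O)OC | intermediate
4 | 3-methylbuta-1,2-diene | CC(C)=C=C | starting material
5 | methyl (2E,6R)-6-hydroxy-3,7,7-trimethylnona-2,8-dienoate | C=CC(C)(C)[C@H](O)CC/C(C)=C/C(=O)OC | intermediate
6 | methyl (2E,6R)-6-(tert-butyldimethylsilyloxy)-3,7,7-trimethylnona-2,8-dienoate | C=CC(C)(C)[C@H](O[Si](C)(C)C(C)(C)C)CC/C(C)=C/C(=O)OC | intermediate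
7 | methyl (2E,6R)-6-(tert-butyldimethylsilyloxy)-8,9-dihydroxy-3,7,7-trimethylnon-2-enoate (both C8 epimers) | OCC(O)C(C)(C)[C@H](O[Si](C)(C)C(C)(C)C)CC/C(C)=C/C(=O)OC | intermediate
8 | methyl (2E,6R)-6-(tert-butyldimethylsilyloxy)-3,7,7-trimethyl-8-oxooct-2-enoate | O=CC(C)(C)[C@H](O[Si](C)(C)C(C)(C)C)CC/C(C)=C/C(=O)OC | intermediate
9 | iodoform (triiodomethane) | IC(I)I | starting material
10 | methyl (2E,6R,8E)-6-(tert-butyldimethylsilyloxy)-9-iodo-3,7,7-trimethylnona-2,8-dienoate | I/C=C/C(C)(C)[C@H](O[Si](C)(C)C(C)(C)C)CC/C(C)=C/C(=O)OC | intermediate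
11 | tributyl(propa-1,2-dien-1-yl)stannane (allenyltributyltin) | C=C=C[Sn](CCCC)(CCCC)CCCC | starting material
12 | methyl (2E,6R,8E)-6-(tert-butyldimethylsilyloxy)-3,7,7-trimethyldodeca-2,8,10,11-tetraenoate | C=C=C/C=C/C(C)(C)[C@H](O[Si](C)(C)C(C)(C)C)CC/C(C)=C/C(=O)OC | intermediate
13 | (2E,6R,8E)-6-(tert-butyldimethylsilyloxy)-3,7,7-trimethyldodeca-2,8,10,11-tetraen-1-ol | C=C=C/C=C/C(C)(C)[C@H](O[Si](C)(C)C(C)(C)C)CC/C(C)=C/CO | intermediate
14 | (2E,6R,8E)-6-(tert-butyldimethylsilyloxy)-3,7,7-trimethyldodeca-2,8,10,11-tetraenal | C=C=C/C=C/C(C)(C)[C@H](O[Si](C)(C)C(C)(C)C)CC/C(C)=C/C=O | intermediate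
15 | (1R,4aS,6R,8aR)-6-(tert-butyldimethylsilyloxy)-5,5,8a-trimethyl-2-methylidene-1,2,4a,5,6,7,8,8a-octahydronaphthalene-1-carbaldehyde (drimane locants 3R,5S,9R,10R; silyloxy equatorial) | C=C1C=C[C@@H]2C(C)(C)[C@H](O[Si](C)(C)C(C)(C)C)CC[C@@]2(C)[C@@H]1C=O | intermediate
16 | [(1R,4aS,6R,8aR)-6-(tert-butyldimethylsilyloxy)-5,5,8a-trimethyl-2-methylidene-1,2,4a,5,6,7,8,8a-octahydronaphthalen-1-yl]methanol | C=C1C=C[C@@H]2C(C)(C)[C@H](O[Si](C)(C)C(C)(C)C)CC[C@@]2(C)[C@@H]1CO | intermediate
17 | [(1R,4aS,6R,8aR)-6-(tert-butyldimethylsilyloxy)-5,5,8a-trimethyl-2-methylidene-1,2,4a,5,6,7,8,8a-octahydronaphthalen-1-yl]methyl acetate | C=C1C=C[C@@H]2C(C)(C)[C@H](O[Si](C)(C)C(C)(C)C)CC[C@@]2(C)[C@@H]1COC(C)=O | intermediate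
18 | [(1R,4aS,6R,8aR)-6-hydroxy-5,5,8a-trimethyl-2-methylidene-1,2,4a,5,6,7,8,8a-octahydronaphthalen-1-yl]methyl acetate (equatorial alcohol) | C=C1C=C[C@@H]2C(C)(C)[C@H](O)CC[C@@]2(C)[C@@H]1COC(C)=O | intermediate
19 | [(1R,4aS,8aR)-5,5,8a-trimethyl-2-methylidene-6-oxo-1,2,4a,5,6,7,8,8a-octahydronaphthalen-1-yl]methyl acetate | C=C1C=C[C@@H]2C(C)(C)C(=O)CC[C@@]2(C)[C@@H]1COC(C)=O | intermediate
20 | [(1R,4aS,6S,8aR)-6-hydroxy-5,5,8a-trimethyl-2-methylidene-1,2,4a,5,6,7,8,8a-octahydronaphthalen-1-yl]methyl acetate (axial alcohol) | C=C1C=C[C@@H]2C(C)(C)[C@@H](O)CC[C@@]2(C)[C@@H]1COC(C)=O | intermediate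
21 | [(1R,4aS,6S,8aR)-6-hydroxy-5,5,8a-trimethyl-2-methylidene-1,2,4a,5,6,7,8,8a-octahydronaphthalen-1-yl]methanol | C=C1C=C[C@@H]2C(C)(C)[C@@H](O)CC[C@@]2(C)[C@@H]1CO | intermediate
22 | umbelliferone (7-hydroxy-2H-chromen-2-one) | O=c1ccc2ccc(O)cc2o1 | starting material
23 | 7-{[(1R,4aS,6S,8aR)-6-hydroxy-5,5,8a-trimethyl-2-methylidene-1,2,4a,5,6,7,8,8a-octahydronaphthalen-1-yl]methoxy}-2H-chromen-2-one (drimane locants 3S,5S,9R,10R) | C=C1C=C[C@@H]2C(C)(C)[C@@H](O)CC[C@@]2(C)[C@@H]1COc1ccc2ccc(=O)oc2c1 | target

Total step count: 15. Longest linear sequence: 15 steps (1 → 23).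

Steps most likely to fail

1. Step 9 (cycloaddition).
- Risk: the two chair foldings of the tether, with the silyloxy group equatorial or axial, may not be told apart well enough. The same holds for endo and exo folding.
- Risk: the Lewis acid may oligomerise the vinylallene before the crowded C5–C10 bond can form.
- Risk: the product alkene may drift into conjugation with the formyl group.
- Fallback: the same [4+2] is run at the acid oxidation level under auxiliary control. It sets out from ester 12 and comes back at alcohol 16. Saponification (LiOH, THF/MeOH/H2O) would give the tetraenoic acid F1. Pivaloyl chloride and Et3N would convert it into the mixed pivalic anhydride F2, which acylates the lithium salt of (4R)-4-benzyl-1,3-oxazolidin-2-one to the N-tetraenoyl oxazolidinone F3. With a slight excess of Me2AlCl the imide forms a chelated cationic aluminium complex, a far stronger dienophile than the enal. In its s-cis form the benzyl group covers the face of C9=C10 that the C3 relay also disfavours, so the two controls are matched. This should give the bicyclic imide F4. Reductive removal of the auxiliary (LiBH4, Et2O/MeOH) gives 16 directly, and the labile aldehyde is never handled.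

2. Step 6 (allenyl transfer).
- Risk: the three-carbon unit may be passed on through its far end, giving propargyl instead of allenyl coupling.
- Risk: transmetallation may be slow enough for homocoupling to compete.
- Risk: the vinylallene may dimerise during a long reaction.
- Fallback: the allene is made by reductive transposition instead of by transfer. It sets out from iodide 10 and comes back at 12. Sonogashira coupling with prop-2-yn-1-ol (PdCl2(PPh3)2, CuI, Et3N, rt) would give the enynol F5. Mitsunobu reaction with 2-nitrobenzenesulfonylhydrazide (PPh3, DEAD, THF, −15 °C) would give the propargylic sulfonylhydrazine F6. On warming to rt, F6 loses the sulfinic acid to give the propargylic diazene F7. Retro-ene loss of nitrogen delivers hydrogen to C7 and leaves C7=C8=C12 (Myers allene synthesis). The hydroxyl group sits on a primary carbon that is propargylic but not allylic, so only the alkyne can take part in the sigmatropic step.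

3. Step 4 (alkene cleavage).
- Risk: osmylation of the hindered vinyl group may become slow enough for attack on the enoate alkene to compete, which would erode the chemoselectivity.
- Fallback: an oxidant with a much larger electronic bias is used. It sets out from 6 and comes back at 8. A peracid (mCPBA, NaHCO3, CH2Cl2, rt) hardly touches conjugated esters and should epoxidise only the vinyl group, giving the terminal epoxide F8. Periodic acid (H5IO6, THF/H2O, 0 °C) then opens and cleaves F8 to aldehyde 8.

Further compounds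
F1 | step 9 | (2E,6R,8E)-6-(tert-butyldimethylsilyloxy)-3,7,7-trimethyldodeca-2,8,10,11-tetraenoic acid | C=C=C/C=C/C(C)(C)[C@H](O[Si](C)(C)C(C)(C)C)CC/C(C)=C/C(=O)O
F2 | step 9 | (2E,6R,8E)-6-(tert-butyldimethylsilyloxy)-3,7,7-trimethyldodeca-2,8,10,11-tetraenoic 2,2-dimethylpropanoic anhydride | C=C=C/C=C/C(C)(C)[C@H](O[Si](C)(C)C(C)(C)C)CC/C(C)=C/C(=O)OC(=O)C(C)(C)C
F3 | step 9 | (4R)-4-benzyl-3-[(2E,6R,8E)-6-(tert-butyldimethylsilyloxy)-3,7,7-trimethyldodeca-2,8,10,11-tetraenoyl]-1,3-oxazolidin-2-one | C=C=C/C=C/C(C)(C)[C@H](O[Si](C)(C)C(C)(C)C)CC/C(C)=C/C(=O)N1[C@H](Cc2ccccc2)COC1=O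
F4 | step 9 | (4R)-4-benzyl-3-{[(1R,4aS,6R,8aR)-6-(tert-butyldimethylsilyloxy)-5,5,8a-trimethyl-2-methylidene-1,2,4a,5,6,7,8,8a-octahydronaphthalen-1-yl]carbonyl}-1,3-oxazolidin-2-one | C=C1C=C[C@@H]2C(C)(C)[C@H](O[Si](C)(C)C(C)(C)C)CC[C@@]2(C)[C@@H]1C(=O)N3[C@H](Cc4ccccc4)COC3=O
F5 | step 6 | methyl (2E,6R,8E)-6-(tert-butyldimethylsilyloxy)-12-hydroxy-3,7,7-trimethyldodeca-2,8-dien-10-ynoate | OCC#C/C=C/C(C)(C)[C@H](O[Si](C)(C)C(C)(C)C)CC/C(C)=C/C(=O)OC
F6 | step 6 | methyl (2E,6R,8E)-12-[1-(2-nitrophenylsulfonyl)hydrazinyl]-6-(tert-butyldimethylsilyloxy)-3,7,7-trimethyldodeca-2,8-dien-10-ynoate | NN(CC#C/C=C/C(C)(C)[C@H](O[Si](C)(C)C(C)(C)C)CC/C(C)=C/C(=O)OC)S(=O)(=O)c1ccccc1[N+](=O)[O-]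
F7 | step 6 | methyl (2E,6R,8E)-12-diazenyl-6-(tert-butyldimethylsilyloxy)-3,7,7-trimethyldodeca-2,8-dien-10-ynoate | N=NCC#C/C=C/C(C)(C)[C@H](O[Si](C)(C)C(C)(C)C)CC/C(C)=C/C(=O)OC
F8 | step 4 | methyl (2E,6R)-6-(tert-butyldimethylsilyloxy)-3,7-dimethyl-7-(oxiran-2-yl)oct-2-enoate (both epoxide epimers) | C1OC1C(C)(C)[C@H](O[Si](C)(C)C(C)(C)C)CC/C(C)=C/C(=O)OC
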